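## Retrosynthetic overview

1. Uprolide D ⇐ the (3R,4R,7R,8R)-3,4:7,8-bis-epoxide of the cembranolide. One transannular epoxonium cascade makes the THF ring, C4, the 3-OH and the 8(19)-methylene: the 7,8-epoxide oxygen opens the 3,4-epoxide at C4, then H-19 is lost. The bis-epoxide ⇐ the 3E,7E-diene by double Shi epoxidation.
2. α-Methylene cis-lactone ⇐ macrocyclic butenolide: 1,4-hydride addition sets C1, and Mannich trapping followed by elimination adds C17.
3. 14-Membered carbocycle ⇐ the C1–C2 bond, the bond the cembrene cyclase makes: an allyl-cation equivalent (π-allyl-Pd from the farnesyl acetate terminus) is captured by a C1 vinylstannane.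
4. Open chain ⇐ (S)-α-methyl aldehyde + 4-stannyl-2-silyloxyfuran: a vinylogous Mukaiyama aldol sets C13 and C14; the lactone ring is bought as a furanone.
5. Aldehyde ⇐ (E,E)-farnesyl acetate: terminal SeO2 oxidation, then Ru–BINAP hydrogenation sets C12. Ring order: lactone (purchased) → carbocycle → tetrahydrofuran.

Assumption: (2E,6E)-farnesyl acetate and 4-bromofuran-2(5H)-one are bought as such. Macrocycles are named with cembrane numbering: C1 = lactone CH carrying C15, C14 = lactone O–CH, C16 = C=O, C17 = exocyclic CH2, C18/C19/C20 = methyls on C4/C8/C12.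

## Route

Step 1
Reactants: 1 (2E,6E)-farnesyl acetate
Product: 2 (2E,6E,10E)-12-hydroxy-3,7,11-trimethyldodeca-2,6,10-trien-1-yl acetate
Conditions: SeO2 (0.3 equiv), salicylic acid (0.1 equiv), t-BuOOH (3 equiv), CH2Cl2, 0 °C to rt
Reagents that add atoms: selenium dioxide O=[Se]=O (catalytic oxygen carrier); tert-butyl hydroperoxide CC(C)(C)OO (terminal oxygen source)
Why: Sharpless–Umbreit catalytic SeO2 allylic oxidation (ene reaction/[2,3]-shift) attacks the most electron-rich terminal isopropylidene group at its (E)-methyl, while the olefin next to the acetate is deactivated.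

Step 2
Reactants: 2 (2E,6E,10E)-12-hydroxy-3,7,11-trimethyldodeca-2,6,10-trien-1-yl acetate
Product: 3 (2E,6E,11S)-12-hydroxy-3,7,11-trimethyldodeca-2,6-dien-1-yl acetate
Conditions: Ru(OAc)2[(S)-BINAP] (1 mol%), H2 (50 atm), MeOH, 25 °C
Reagents that add atoms: none
Why: Noyori hydroxyl-directed asymmetric hydrogenation reduces only the olefin chelated through the free OH, and the (S)-BINAP complex, adding H2 to the same C=C–CH2OH chelate face that turns geraniol into (R)-citronellol, is predicted to make C11 (cembrane C12) S, a sense to be confirmed on the first batch.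

Step 3
Reactants: 3 (2E,6E,11S)-12-hydroxy-3,7,11-trimethyldodeca-2,6-dien-1-yl acetate
Product: 4 (2E,6E,11S)-3,7,11-trimethyl-12-oxododeca-2,6-dien-1-yl acetate
Conditions: Cu(MeCN)4OTf (5 mol%), 2,2'-bipyridine (5 mol%), TEMPO (5 mol%), N-methylimidazole (10 mol%), air, MeCN, rt
Reagents that add atoms: none
Why: Stahl aerobic Cu/TEMPO oxidation converts the primary alcohol to the aldehyde under neutral conditions that do not epimerise the α-methyl stereocentre.

Step 4
Reactants: 5 4-bromofuran-2(5H)-one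
Product: 6 4-(tributylstannyl)furan-2(5H)-one
Conditions: (Bu3Sn)2 (1.1 equiv), Pd(PPh3)4 (3 mol%), THF, reflux
Reagents that add atoms: hexabutylditin CCCC[Sn](CCCC)(CCCC)[Sn](CCCC)(CCCC)CCCC
Why: Pd-catalysed stannylation (oxidative addition into the activated vinylogous acyl bromide, Sn–Sn transmetalation, reductive elimination) gives the known β-stannyl butenolide.

Step 5
Reactants: 6 4-(tributylstannyl)furan-2(5H)-one
Product: 7 tributyl[5-(trimethylsilyloxy)furan-3-yl]stannane
Conditions: TMSOTf (1.1 equiv), Et3N (1.3 equiv), CH2Cl2, 0 °C; pentane, filtration under Ar, used crude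
Reagents that add atoms: trimethylsilyl trifluoromethanesulfonate C[Si](C)(C)OS(=O)(=O)C(F)(F)F
Why: Soft enolisation (γ-deprotonation and O-silylation, driven by furan aromatisation) is the standard entry to 2-silyloxyfurans and leaves the electron-poor vinyl–tin bond intact.

Step 6
Reactants: 4 (2E,6E,11S)-3,7,11-trimethyl-12-oxododeca-2,6-dien-1-yl acetate; 7 tributyl[5-(trimethylsilyloxy)furan-3-yl]stannane
Product: 8 (5S)-5-[(1R,2S,6E,10E)-12-acetoxy-1-hydroxy-2,6,10-trimethyldodeca-6,10-dien-1-yl]-4-(tributylstannyl)furan-2(5H)-one (cembrane C12 S, C13 R, C14 of target configuration; the label 5S arises only because tin outranks oxygen)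
Conditions: BF3·OEt2 (1.2 equiv), CH2Cl2, −78 °C; aq NaHCO3
Reagents that add atoms: none
Why: Vinylogous Mukaiyama aldol in which the silyloxyfuran attacks through C5 on the Felkin–Anh face of the α-methyl aldehyde (12,13-syn, hence 13R) via the open threo-selective transition state usual for BF3-promoted 2-silyloxyfuran additions (13,14-syn), the in-plane 4-SnBu3 group tolerating only the aldehyde H as its neighbour there.

Step 7
Reactants: 8 (5S)-5-[(1R,2S,6E,10E)-12-acetoxy-1-hydroxy-2,6,10-trimethyldodeca-6,10-dien-1-yl]-4-(tributylstannyl)furan-2(5H)-one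
Product: 9 (12S,13R,14R)-13-hydroxycembra-1(15),3E,7E-trien-16,14-olide
Conditions: Pd2(dba)3 (10 mol%), AsPh3 (40 mol%), LiCl (3 equiv), NMP, 50 °C, syringe-pump addition (final 1 mM)
Reagents that add atoms: none
Why: Intramolecular Stille sp2–sp3 coupling in which Pd(0) ionises the primary allylic acetate to a syn-π-allyl cation equivalent that is captured at its unhindered CH2 terminus by the C1 vinyl group, closing the 14-membered ring at C1–C2 with the 3E olefin retained and no stereocentre touched.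

Step 8
Reactants: 9 (12S,13R,14R)-13-hydroxycembra-1(15),3E,7E-trien-16,14-olide
Product: 11 (1S,12S,13R,14R)-17-(dimethylamino)-13-hydroxycembra-3E,7E-dien-16,14-olide (C15 epimers), via bis-silyl ketene acetal 10 (not isolated)
Conditions: Cu(OAc)2·H2O (5 mol%), 1,2-bis(diphenylphosphino)benzene (5 mol%), (EtO)2MeSiH (3.5 equiv), toluene, rt; then CH2=NMe2+ I− (3 equiv), CH2Cl2, rt; aq NaHCO3
Reagents that add atoms: N,N-dimethylmethyleneiminium iodide (Eschenmoser's salt) C=[N+](C)C.[I-]
Why: After fast Cu-catalysed O-silylation of the 13-OH, Cu–H 1,4-reduction (Stryker/Lipshutz type) delivers hydride to C1 on the lactone face anti to the C13 substituent on C14 (H-1 cis to H-14, i.e. 1S, cis-lactone), and the silyl ketene acetal is trapped by Eschenmoser's salt in a Mannich reaction whose C15 configuration is irrelevant.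

Step 9
Reactants: 11 (1S,12S,13R,14R)-17-(dimethylamino)-13-hydroxycembra-3E,7E-dien-16,14-olide
Product: 13 (1S,12S,13R,14R)-13-hydroxycembra-3E,7E,15(17)-trien-16,14-olide, via trimethylammonium iodide 12 (not isolated)
Conditions: MeI (10 equiv), MeOH–CH2Cl2, rt; evaporate; aq NaHCO3/EtOAc, rt
Reagents that add atoms: none
Why: Exhaustive N-methylation followed by E1cB (Hofmann-type) loss of trimethylamine across C15–C17 unveils the α-methylene lactone without touching any stereocentre of the target.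

Step 10
Reactants: 13 (1S,12S,13R,14R)-13-hydroxycembra-3E,7E,15(17)-trien-16,14-olide
Product: 14 (1S,3R,4R,7R,8R,12S,13R,14R)-3,4:7,8-diepoxy-13-hydroxycembr-15(17)-en-16,14-olide
Conditions: Shi ketone (D-fructose-derived, 0.6 equiv), Oxone (3 equiv), K2CO3, Bu4NHSO4 (cat.), MeCN–(MeO)2CH2/aq Na2B4O7–EDTA buffer (pH 10.5), 0 °C
Reagents that add atoms: potassium peroxymonosulfate (Oxone) [K+].[O-]S(=O)(=O)OO
Why: Shi asymmetric epoxidation, in which the chiral dioxirane epoxidises both E-trisubstituted olefins through the spiro transition state on the face that gives (R,R)-type epoxides (3R,4R and 7R,8R under reagent control), while the electron-poor methylene lactone is inert to the electrophilic oxidant.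

Step 11
Reactants: 14 (1S,3R,4R,7R,8R,12S,13R,14R)-3,4:7,8-diepoxy-13-hydroxycembr-15(17)-en-16,14-olide
Product: 18 uprolide D, via 13-O-TMS bis-epoxide 15 (not isolated), via silylated bicyclic epoxonium triflate 16 (not isolated), via 3,13-bis-O-TMS uprolide D 17 (not isolated)
Conditions: TMSOTf (2.2 equiv), 2,6-di-tert-butyl-4-methylpyridine (3 equiv), CH2Cl2, −78 to −30 °C; then aq citric acid/THF, 0 °C
Reagents that add atoms: none
Why: Proposed new method: after capping of the 13-OH, silylation of the 3,4-epoxide makes tertiary C4 electrophilic, the 7,8-epoxide oxygen attacks it anti in the 5-exo mode (inversion at C4 gives 4S; the C3–O and C7–O bonds are untouched, giving 3R, 7R and the cis-THF), and the bicyclic epoxonium ion breaks its tertiary C8–O bond with loss of a C19 proton to the hindered pyridine to give the 8(19)-methylene, the alternative start (isomerisation of the 7,8-epoxide to the 7-silyloxy-8(19)-ene, whose oxygen then opens the 3,4-epoxide at C4) converging on the same product; the closest known reactions are Lewis-acid epoxonium-relay cascades of 1,5-diepoxides to tetrahydrofurans and the TMSOTf/base isomerisation of trisubstituted epoxides to exo-methylene allylic silyl ethers.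

## Compound list

1 | (2E,6E)-farnesyl acetate | CC(=O)OC/C=C(\C)CC/C=C(\C)CCC=C(C)C | starting material
2 | (2E,6E,10E)-12-hydroxy-3,7,11-trimethyldodeca-2,6,10-trien-1-yl acetate | CC(=O)OC/C=C(\C)CC/C=C(\C)CC/C=C(\C)CO | intermediate
3 | (2E,6E,11S)-12-hydroxy-3,7,11-trimethyldodeca-2,6-dien-1-yl acetate | CC(=O)OC/C=C(\C)CC/C=C(\C)CCC[C@H](C)CO | intermediate
4 | (2E,6E,11S)-3,7,11-trimethyl-12-oxododeca-2,6-dien-1-yl acetate | CC(=O)OC/C=C(\C)CC/C=C(\C)CCC[C@H](C)C=O | intermediate
5 | 4-bromofuran-2(5H)-one | O=C1C=C(Br)CO1 | starting material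
6 | 4-(tributylstannyl)furan-2(5H)-one | O=C1C=C([Sn](CCCC)(CCCC)CCCC)CO1 | intermediate
7 | tributyl[5-(trimethylsilyloxy)furan-3-yl]stannane | C[Si](C)(C)Oc1cc([Sn](CCCC)(CCCC)CCCC)co1 | intermediate
8 | (5S)-5-[(1R,2S,6E,10E)-12-acetoxy-1-hydroxy-2,6,10-trimethyldodeca-6,10-dien-1-yl]-4-(tributylstannyl)furan-2(5H)-one | CC(=O)OC/C=C(\C)CC/C=C(\C)CCC[C@H](C)[C@@H](O)[C@@H]1OC(=O)C=C1[Sn](CCCC)(CCCC)CCCC | intermediate
9 | (12S,13R,14R)-13-hydroxycembra-1(15),3E,7E-trien-16,14-olide (macrocyclic butenolide) | O=C1C=C2C/C=C(\C)CC/C=C(\C)CCC[C@H](C)[C@@H](O)[C@@H]2O1 | intermediate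
10 | (1S,12S,13R,14R)-13,16-bis[diethoxy(methyl)silyloxy]-14,16-epoxycembra-3E,7E,15-triene (bis-silyl ketene acetal, formed in situ) | CCO[Si](C)(OCC)OC1=C[C@@H]2C/C=C(\C)CC/C=C(\C)CCC[C@H](C)[C@@H](O[Si](C)(OCC)OCC)[C@@H]2O1 | intermediate
11 | (1S,12S,13R,14R)-17-(dimethylamino)-13-hydroxycembra-3E,7E-dien-16,14-olide (C15 epimers) | O=C1C(CN(C)C)[C@@H]2C/C=C(\C)CC/C=C(\C)CCC[C@H](C)[C@@H](O)[C@@H]2O1 | intermediate
12 | trimethylammonium iodide of 11 (formed in situ) | O=C1C(C[N+](C)(C)C)[C@@H]2C/C=C(\C)CC/C=C(\C)CCC[C@H](C)[C@@H](O)[C@@H]2O1.[I-] | intermediate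
13 | (1S,12S,13R,14R)-13-hydroxycembra-3E,7E,15(17)-trien-16,14-olide | O=C1C(=C)[C@@H]2C/C=C(\C)CC/C=C(\C)CCC[C@H](C)[C@@H](O)[C@@H]2O1 | intermediate
14 | (1S,3R,4R,7R,8R,12S,13R,14R)-3,4:7,8-diepoxy-13-hydroxycembr-15(17)-en-16,14-olide | O=C1C(=C)[C@@H]2C[C@H]3O[C@]3(C)CC[C@H]4O[C@]4(C)CCC[C@H](C)[C@@H](O)[C@@H]2O1 | intermediate
15 | 13-O-trimethylsilyl ether of 14 (formed in situ) | O=C1C(=C)[C@@H]2C[C@H]3O[C@]3(C)CC[C@H]4O[C@]4(C)CCC[C@H](C)[C@@H](O[Si](C)(C)C)[C@@H]2O1 | intermediate
16 | 3,13-bis-O-trimethylsilyl 4,7-epoxy-7,8-epoxonium triflate (oxonium oxygen bonded to C4, C7 and C8; formed in situ) | O=C1C(=C)[C@@H]2C[C@@H](O[Si](C)(C)C)[C@]3(C)CC[C@H]4[O+]3[C@]4(C)CCC[C@H](C)[C@@H](O[Si](C)(C)C)[C@@H]2O1.[O-]S(=O)(=O)C(F)(F)F | intermediate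
17 | 3,13-bis-O-trimethylsilyl uprolide D (formed in situ) | C=C1CCC[C@H](C)[C@@H](O[Si](C)(C)C)[C@@H]2OC(=O)C(=C)[C@@H]2C[C@@H](O[Si](C)(C)C)[C@]2(C)CC[C@H]1O2 | intermediate
18 | uprolide D, (1S,3R,4S,7R,12S,13R,14R)-4,7-epoxy-3,13-dihydroxycembra-8(19),15(17)-dien-16,14-olide | C=C1CCC[C@H](C)[C@@H](O)[C@@H]2OC(=O)C(=C)[C@@H]2C[C@@H](O)[C@]2(C)CC[C@H]1O2 | target

## Step count and risks

Total step count: 11. Longest linear sequence: 9 steps (1 → 18 through steps 1, 2, 3, 6, 7, 8, 9, 10, 11).

Most likely to fail: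

**Step 11 (epoxonium cascade).** The risks are non-selective proton loss from the C8 cation (Δ8 isomers), hydride shift, or opening in the other direction. Fallback: set out from 14 and run the cascade with water as the terminating nucleophile (cat. camphorsulfonic acid, THF–H2O). This traps the epoxonium ion at C8 as (8S)-8-hydroxy-8,19-dihydrouprolide D F1; the C8 configuration is irrelevant. The two secondary hydroxyls are silylated (TESCl, imidazole, DMF) to give 3,13-bis-O-triethylsilyl-8-hydroxy-8,19-dihydrouprolide D F2. The remaining tertiary alcohol is dehydrated toward its methyl group (SOCl2, pyridine, −20 °C) to give 3,13-bis-O-triethylsilyl uprolide D F3. Removal of the silyl groups (HF·pyridine, THF) rejoins the route at 18.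

**Step 7 (Stille macrocyclisation).** The risks are slow transmetalation of the electron-poor stannane, β-hydride loss from the π-allyl complex, and oligomers. Fallback: set out from 3 and 6 and couple them intermolecularly at normal concentration (Pd2(dba)3, LiCl, DMF) to give 4-[(2E,6E,11S)-12-hydroxy-3,7,11-trimethyldodeca-2,6-dien-1-yl]furan-2(5H)-one F4. Oxidise (Cu/TEMPO/air) to 4-[(2E,6E,11S)-3,7,11-trimethyl-12-oxododeca-2,6-dien-1-yl]furan-2(5H)-one F5. Close the ring at C13–C14 instead, by an intramolecular vinylogous Mukaiyama aldol: TMSOTf and iPr2NEt at −78 °C give (2S,6E,10E)-2,6,10-trimethyl-12-[5-(trimethylsilyloxy)furan-3-yl]dodeca-6,10-dienal F6, which is added slowly to BF3·OEt2 at high dilution. This comes back to the route at 9. Its own weak points are C13/C14 control inside the ring and possible enolisation of the aldehyde during silylation.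

**Step 6 (aldol with the stannyl silyloxyfuran).** The risks are instability of 7 and low Felkin/threo selectivity next to the bulky tin group. Fallback: set out from 5 and 4 and avoid tin altogether. Silylate 5 (TMSOTf, Et3N) to 4-bromo-2-(trimethylsilyloxy)furan F7. Run the same BF3 aldol with 4 to obtain (5S)-5-[(1R,2S,6E,10E)-12-acetoxy-1-hydroxy-2,6,10-trimethyldodeca-6,10-dien-1-yl]-4-bromofuran-2(5H)-one F8. Close the C1–C2 bond by a Ni-catalysed reductive cross-electrophile coupling of the vinyl bromide with the allylic acetate (NiBr2·glyme, 4,4'-di-tert-butyl-2,2'-bipyridine, Zn, DMA, high dilution), which comes back to the route at 9. This macrocyclisation is known only intermolecularly.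

Further compounds
F1 | step 11 | (8S)-8-hydroxy-8,19-dihydrouprolide D | C[C@]1(O)CCC[C@H](C)[C@@H](O)[C@@H]2OC(=O)C(=C)[C@@H]2C[C@@H](O)[C@]2(C)CC[C@H]1O2
F2 | step 11 | 3,13-bis-O-triethylsilyl-8-hydroxy-8,19-dihydrouprolide D | C[C@]1(O)CCC[C@H](C)[C@@H](O[Si](CC)(CC)CC)[C@@H]2OC(=O)C(=C)[C@@H]2C[C@@H](O[Si](CC)(CC)CC)[C@]2(C)CC[C@H]1O2
F3 | step 11 | 3,13-bis-O-triethylsilyl uprolide D | C=C1CCC[C@H](C)[C@@H](O[Si](CC)(CC)CC)[C@@H]2OC(=O)C(=C)[C@@H]2C[C@@H](O[Si](CC)(CC)CC)[C@]2(C)CC[C@H]1O2
F4 | step 7 | 4-[(2E,6E,11S)-12-hydroxy-3,7,11-trimethyldodeca-2,6-dien-1-yl]furan-2(5H)-one | O=C1C=C(C/C=C(\C)CC/C=C(\C)CCC[C@H](C)CO)CO1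
F5 | step 7 | 4-[(2E,6E,11S)-3,7,11-trimethyl-12-oxododeca-2,6-dien-1-yl]furan-2(5H)-one | O=C1C=C(C/C=C(\C)CC/C=C(\C)CCC[C@H](C)C=O)CO1
F6 | step 7 | (2S,6E,10E)-2,6,10-trimethyl-12-[5-(trimethylsilyloxy)furan-3-yl]dodeca-6,10-dienal | C[Si](C)(C)Oc1cc(C/C=C(\C)CC/C=C(\C)CCC[C@H](C)C=O)co1
F7 | step 6 | 4-bromo-2-(trimethylsilyloxy)furan | C[Si](C)(C)Oc1cc(Br)co1
F8 | step 6 | (5S)-5-[(1R,2S,6E,10E)-12-acetoxy-1-hydroxy-2,6,10-trimethyldodeca-6,10-dien-1-yl]-4-bromofuran-2(5H)-one | CC(=O)OC/C=C(\C)CC/C=C(\C)CCC[C@H](C)[C@@H](O)[C@@H]1OC(=O)C=C1Br
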